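**Plan** (labdane numbering C1–C20 throughout; the target is read as the 3S,5S,9R,10S,13R isomer, an ent-labdane with an axial 3-acetoxy group trans to the C10 methyl group)

- Retrosynthesis: the C15 acid is masked as its tert-butyl ester; C9–C10 (ring B) and C4–C5 (ring A) are then cut in one operation, which turns ring A into the 1,2,2-trimethylcyclopentane of camphoric acid with C5 outside the ring as a carbinol; last, C6–C7 is cut (enolate alkylation).
- Forward: a cyclopentyl methyl ketone from (+)-camphoric acid and an allylic bromide carrying a 2-(silylmethyl)alkene from (R)-citronellic acid are joined. The five-membered ring is kept until the key step, where C4 shifts from C10 to C5 (ring A becomes six-membered) and the resulting C10 cation closes ring B on the allylsilane, which also delivers the C8=C17 methylene.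
- Feature that allows it: C5 is a secondary leaving-group carbon next to quaternary C10, whose neighbour C4 (gem-dimethyl, also quaternary) is the best migrating group; the shift gives exactly the tertiary C10 cation with the C5 side chain that labdane ring B closure needs.
- Stereochemistry: C3 from camphoric acid (Baeyer–Villiger, retention); C13 from citronellic acid; C5 from a CBS reduction (inverted in the shift); C10 by capture anti to the migrating carbon (the camphoric quaternary centre is matched); C9 from the alkene geometry fixed by Wittig olefination and stereoretentive Negishi coupling.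

Key step: step 14

**Step 1**
Reactants: 1 (1R,3S)-(+)-camphoric acid
Product: 2 (1R,5S)-1,8,8-trimethyl-3-oxabicyclo[3.2.1]octane-2,4-dione (camphoric anhydride)
Conditions: Ac2O, 140 °C
Reagents that add atoms: none
Why: the cis-1,3-diacid should close to the cyclic anhydride by dehydration (anhydride formation) without touching either stereocentre.

**Step 2**
Reactants: 2 camphoric anhydride
Product: 3 (1R,3S)-3-acetyl-1,2,2-trimethylcyclopentane-1-carboxylic acid
Conditions: MeMgBr (1.05 equiv), THF, −78 °C; aq. HCl
Reagents that add atoms: methylmagnesium bromide, C[Mg]Br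
Why: Grignard mono-addition to a cyclic anhydride should occur at the less hindered carbonyl (on the CH carbon, not on the quaternary carbon) and stop at the keto carboxylate in the cold, where C3 is not epimerised.

**Step 3**
Reactants: 3 keto acid
Product: 4 (1R,3S)-3-acetoxy-1,2,2-trimethylcyclopentane-1-carboxylic acid
Conditions: m-CPBA, CF3CO2H (cat.), CH2Cl2, 25 °C
Reagents that add atoms: 3-chloroperbenzoic acid, OOC(=O)c1cccc(Cl)c1
Why: Baeyer–Villiger oxidation, in which the secondary ring carbon migrates in preference to methyl with retention, so the C3–C bond becomes the C3–O bond of the final acetate with unchanged (S) configuration.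

**Step 4**
Reactants: 4 acetoxy acid
Product: 5 1-[(1R,3S)-3-hydroxy-1,2,2-trimethylcyclopentyl]ethan-1-one
Conditions: MeLi (5 equiv), Et2O, 0 → 25 °C; inverse quench into aq. NH4Cl
Reagents that add atoms: methyllithium, [Li]C
Why: addition of methyllithium to the lithium carboxylate should give the methyl ketone on work-up (ketone synthesis from a carboxylic acid), while the same reagent cleaves the acetate to the free C3 alcohol needed for the next coupling.

**Step 5**
Reactants: 6 (R)-(+)-citronellic acid
Product: 7 tert-butyl (3R)-3,7-dimethyloct-6-enoate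
Conditions: Boc2O, DMAP (cat.), t-BuOH, 30 °C
Reagents that add atoms: di-tert-butyl dicarbonate, CC(C)(C)OC(=O)OC(=O)OC(C)(C)C
Why: DMAP-catalysed tert-butyl ester formation through the mixed carbonic anhydride, under non-acidic conditions that should leave the trisubstituted alkene and C13 untouched.

**Step 6**
Reactants: 7 tert-butyl citronellate
Product: 8 tert-butyl (3R)-3-methyl-6-oxohexanoate
Conditions: O3, CH2Cl2, −78 °C; then PPh3
Reagents that add atoms: ozone, [O-][O+]=O
Why: ozonolysis with reductive work-up should cleave the only C=C bond to the aldehyde whose carbonyl carbon becomes C9.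

**Step 7**
Reactants: 8 aldehyde; 9 ethyl (triphenyl-λ5-phosphanylidene)acetate
Product: 11 8-tert-butyl 1-ethyl (2Z,6R)-2-bromo-6-methyloct-2-enedioate, via bromo ylide 10 (not isolated)
Conditions: 9, NBS, CH2Cl2, −20 °C; then 8, 25 °C
Reagents that add atoms: N-bromosuccinimide, O=C1CCC(=O)N1Br
Why: bromination of the stabilised ylide followed by Wittig olefination should give the alkene with the ester trans to the alkyl chain (Z by CIP because of bromine), which is the later C7/C11 trans relation.

**Step 8**
Reactants: 11 bromo enoate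
Product: 12 8-tert-butyl 1-ethyl (2Z,6R)-6-methyl-2-[(trimethylsilyl)methyl]oct-2-enedioate
Conditions: Me3SiCH2MgCl, ZnCl2, THF, 0 °C; then 11, Pd(PPh3)4 (5 mol %), 45 °C
Reagents that add atoms: (trimethylsilyl)methylmagnesium chloride, C[Si](C)(C)C[Mg]Cl
Why: Negishi coupling of an alkenyl bromide with an alkylzinc reagent lacking β-hydrogens should proceed at zerovalent palladium with retention of alkene geometry and without attack on either ester.

**Step 9**
Reactants: 12 silylmethyl enoate
Product: 13 tert-butyl (3R,6Z)-8-hydroxy-3-methyl-7-[(trimethylsilyl)methyl]oct-6-enoate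
Conditions: i-Bu2AlH (2.2 equiv), CH2Cl2, −78 °C; aq. potassium sodium tartrate
Reagents that add atoms: none
Why: hydride reduction of the conjugated ethyl ester to the allylic alcohol should be much faster at −78 °C than reduction of the bulky tert-butyl ester.

**Step 10**
Reactants: 13 allylic alcohol
Product: 14 tert-butyl (3R,6E)-8-bromo-3-methyl-7-[(trimethylsilyl)methyl]oct-6-enoate
Conditions: CBr4, PPh3, 2,6-lutidine, CH2Cl2, −20 °C
Reagents that add atoms: carbon tetrabromide, BrC(Br)(Br)Br
Why: Appel bromination under buffered neutral conditions should replace the primary allylic hydroxyl by SN2 without protodesilylation or change of alkene geometry.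

**Step 11**
Reactants: 5 hydroxy ketone; 14 allylic bromide
Product: 15 tert-butyl (3R,6Z)-10-[(1R,3S)-3-hydroxy-1,2,2-trimethylcyclopentyl]-3-methyl-10-oxo-7-[(trimethylsilyl)methyl]dec-6-enoate
Conditions: LiN(i-Pr)2 (2.2 equiv), THF, −78 → −30 °C; then 14, −78 → −20 °C
Reagents that add atoms: none
Why: alkylation of the kinetic lithium enolate (C3 alkoxide as spectator) should form C6–C7, because the methyl ketone can enolise on one side only (C10 is quaternary) and the primary allylic bromide reacts by SN2.

**Step 12**
Reactants: 15 hydroxy ketone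
Product: 16 tert-butyl (3R,6Z)-10-[(1R,3S)-3-acetoxy-1,2,2-trimethylcyclopentyl]-3-methyl-10-oxo-7-[(trimethylsilyl)methyl]dec-6-enoate
Conditions: Ac2O, DMAP, pyridine, CH2Cl2, 25 °C
Reagents that add atoms: acetic anhydride, CC(=O)OC(C)=O
Why: DMAP-catalysed O-acylation installs the acetate of the target at the O–H bond only, so C3 keeps its configuration.

**Step 13**
Reactants: 16 acetoxy ketone
Product: 17 tert-butyl (3R,6Z,10R)-10-[(1R,3S)-3-acetoxy-1,2,2-trimethylcyclopentyl]-10-hydroxy-3-methyl-7-[(trimethylsilyl)methyl]dec-6-enoate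
Conditions: (S)-Me-CBS oxazaborolidine (0.5 equiv), catecholborane (1.5 equiv), toluene, −40 °C
Reagents that add atoms: none
Why: CBS reduction, in which the tert-alkyl group is the large and the CH2 chain the small ketone substituent, so the (S)-catalyst should give the R carbinol (C5 of the labdane) by reagent control, and catecholborane should spare the alkene and both esters.

**Step 14**
Reactants: 17 carbinol
Product: 19 tert-butyl (3R)-5-[(1R,4aS,6S,8aS)-6-acetoxy-5,5,8a-trimethyl-2-methylidenedecahydronaphthalen-1-yl]-3-methylpentanoate, via triflate 18 (not isolated)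
Conditions: Tf2O (1.2 equiv), 2,6-di-tert-butyl-4-methylpyridine (3 equiv), CH2Cl2, −78 → −20 °C; Et3N quench at −78 °C
Reagents that add atoms: triflic anhydride, O=S(=O)(OS(=O)(=O)C(F)(F)F)C(F)(F)F (its atoms stay in 18 only)
Why: Proposed new method: the secondary neopentyl-type triflate 18 should ionise with assistance of the antiperiplanar C10–C4 bond, so that C4 shifts from C10 to C5 (Wagner–Meerwein/Demjanov-type expansion of the five-membered ring to ring A) and leaves the tertiary C10 cation, the monocyclic cation of labdane biosynthesis, which the allylsilane traps with loss of the silyl group to triflate. The closest known reaction types are the solvolytic ring expansion of cyclopentylcarbinyl sulfonates and the allylsilane-terminated cation–olefin cyclisation of monocyclic terpenoid cations; their union in one flask on this substrate is new. Ring A arises by the 1,2-shift (expansion by one carbon), ring B by 6-endo attack of alkene carbon C9 on C10 through a chair transition state, and the β-silyl cation at C8 can only collapse to the exocyclic C8=C17 alkene. C5 is set by inversion (C4 enters anti to the triflate, R carbinol to 5S); C10 by capture anti to the departing C4, which gives 10S from the camphoric R centre and is also the outcome expected from chair–chair closure of a free cation with the C5 chain equatorial; C9 by the alkene geometry (C7 trans to C11), which places C11 equatorial and cis to the C10 methyl group. The step needs C4 to migrate rather than C1 or the methyl group; C4 is the only tertiary migrating carbon and the C4–C10 bond joins two quaternary centres, so it is the weakest and most electron-rich of the three. The C3 oxygen is carried as the acetate because an acyloxy group should not drive a Grob-type fragmentation of the C10 cation as a free or silylated hydroxyl could.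

**Step 15**
Reactants: 19 bicyclic tert-butyl ester
Product: 21 (3R)-5-[(1R,4aS,6S,8aS)-6-acetoxy-5,5,8a-trimethyl-2-methylidenedecahydronaphthalen-1-yl]-3-methylpentanoic acid (target), via trimethylsilyl ester 20 (not isolated)
Conditions: Me3SiOTf, 2,6-lutidine, CH2Cl2, 0 °C; then aq. buffer pH 5
Reagents that add atoms: trimethylsilyl triflate, C[Si](C)(C)OS(=O)(=O)C(F)(F)F (its silyl group stays in 20 only)
Why: silyl triflate-mediated cleavage of the tert-butyl ester (O-silylation, loss of the tert-butyl cation as isobutene to the base) is non-protic and should spare the acid-labile exocyclic alkene and the acetate, and the silyl ester hydrolyses on work-up.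

**Compound list**

1 | (1R,3S)-(+)-camphoric acid | C[C@]1(CC[C@@H](C1(C)C)C(=O)O)C(=O)O | starting material
2 | (1R,5S)-1,8,8-trimethyl-3-oxabicyclo[3.2.1]octane-2,4-dione | C[C@@]12CC[C@@H](C1(C)C)C(=O)OC2=O | intermediate
3 | (1R,3S)-3-acetyl-1,2,2-trimethylcyclopentane-1-carboxylic acid | C[C@]1(CC[C@@H](C1(C)C)C(C)=O)C(=O)O | intermediate
4 | (1R,3S)-3-acetoxy-1,2,2-trimethylcyclopentane-1-carboxylic acid | C[C@]1(CC[C@@H](C1(C)C)OC(C)=O)C(=O)O | intermediate
5 | 1-[(1R,3S)-3-hydroxy-1,2,2-trimethylcyclopentyl]ethan-1-one | C[C@]1(CC[C@@H](C1(C)C)O)C(C)=O | intermediate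
6 | (R)-(+)-citronellic acid, (3R)-3,7-dimethyloct-6-enoic acid | C[C@H](CCC=C(C)C)CC(=O)O | starting material
7 | tert-butyl (3R)-3,7-dimethyloct-6-enoate | C[C@H](CCC=C(C)C)CC(=O)OC(C)(C)C | intermediate
8 | tert-butyl (3R)-3-methyl-6-oxohexanoate | C[C@H](CCC=O)CC(=O)OC(C)(C)C | intermediate
9 | ethyl (triphenyl-λ5-phosphanylidene)acetate | CCOC(=O)C=P(c1ccccc1)(c1ccccc1)c1ccccc1 | starting material
10 | ethyl bromo(triphenyl-λ5-phosphanylidene)acetate | CCOC(=O)C(Br)=P(c1ccccc1)(c1ccccc1)c1ccccc1 | intermediate (not isolated)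
11 | 8-tert-butyl 1-ethyl (2Z,6R)-2-bromo-6-methyloct-2-enedioate | CCOC(=O)/C(Br)=C/CC[C@@H](C)CC(=O)OC(C)(C)C | intermediate
12 | 8-tert-butyl 1-ethyl (2Z,6R)-6-methyl-2-[(trimethylsilyl)methyl]oct-2-enedioate | CCOC(=O)/C(C[Si](C)(C)C)=C/CC[C@@H](C)CC(=O)OC(C)(C)C | intermediate
13 | tert-butyl (3R,6Z)-8-hydroxy-3-methyl-7-[(trimethylsilyl)methyl]oct-6-enoate | OC/C(C[Si](C)(C)C)=C/CC[C@@H](C)CC(=O)OC(C)(C)C | intermediate
14 | tert-butyl (3R,6E)-8-bromo-3-methyl-7-[(trimethylsilyl)methyl]oct-6-enoate | BrC/C(C[Si](C)(C)C)=C/CC[C@@H](C)CC(=O)OC(C)(C)C | intermediate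
15 | tert-butyl (3R,6Z)-10-[(1R,3S)-3-hydroxy-1,2,2-trimethylcyclopentyl]-3-methyl-10-oxo-7-[(trimethylsilyl)methyl]dec-6-enoate | C[C@]1(CC[C@@H](C1(C)C)O)C(=O)CC/C(C[Si](C)(C)C)=C/CC[C@@H](C)CC(=O)OC(C)(C)C | intermediate
16 | tert-butyl (3R,6Z)-10-[(1R,3S)-3-acetoxy-1,2,2-trimethylcyclopentyl]-3-methyl-10-oxo-7-[(trimethylsilyl)methyl]dec-6-enoate | C[C@]1(CC[C@@H](C1(C)C)OC(C)=O)C(=O)CC/C(C[Si](C)(C)C)=C/CC[C@@H](C)CC(=O)OC(C)(C)C | intermediate
17 | tert-butyl (3R,6Z,10R)-10-[(1R,3S)-3-acetoxy-1,2,2-trimethylcyclopentyl]-10-hydroxy-3-methyl-7-[(trimethylsilyl)methyl]dec-6-enoate | C[C@]1(CC[C@@H](C1(C)C)OC(C)=O)[C@H](O)CC/C(C[Si](C)(C)C)=C/CC[C@@H](C)CC(=O)OC(C)(C)C | intermediate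
18 | tert-butyl (3R,6Z,10R)-10-[(1R,3S)-3-acetoxy-1,2,2-trimethylcyclopentyl]-3-methyl-10-[(trifluoromethanesulfonyl)oxy]-7-[(trimethylsilyl)methyl]dec-6-enoate | C[C@]1(CC[C@@H](C1(C)C)OC(C)=O)[C@H](OS(=O)(=O)C(F)(F)F)CC/C(C[Si](C)(C)C)=C/CC[C@@H](C)CC(=O)OC(C)(C)C | intermediate (not isolated)
19 | tert-butyl (3R)-5-[(1R,4aS,6S,8aS)-6-acetoxy-5,5,8a-trimethyl-2-methylidenedecahydronaphthalen-1-yl]-3-methylpentanoate | C=C1CC[C@@H]2C(C)(C)[C@@H](OC(C)=O)CC[C@@]2(C)[C@@H]1CC[C@@H](C)CC(=O)OC(C)(C)C | intermediate
20 | trimethylsilyl (3R)-5-[(1R,4aS,6S,8aS)-6-acetoxy-5,5,8a-trimethyl-2-methylidenedecahydronaphthalen-1-yl]-3-methylpentanoate | C=C1CC[C@@H]2C(C)(C)[C@@H](OC(C)=O)CC[C@@]2(C)[C@@H]1CC[C@@H](C)CC(=O)O[Si](C)(C)C | intermediate (not isolated)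
21 | (3R)-5-[(1R,4aS,6S,8aS)-6-acetoxy-5,5,8a-trimethyl-2-methylidenedecahydronaphthalen-1-yl]-3-methylpentanoic acid | C=C1CC[C@@H]2C(C)(C)[C@@H](OC(C)=O)CC[C@@]2(C)[C@@H]1CC[C@@H](C)CC(=O)O | target

**Total step count:** 15
**Longest linear sequence:** 11 steps (steps 5–15, from 6); the camphoric branch is 9 steps (steps 1–4 and 11–15).

**Steps most likely to fail**

1. Step 14 (proposed new method).
   - What may go wrong: migration of C1 or of the methyl group instead of C4; loss of the triflate or of the C10 cation by elimination before ring B closes; closure on the wrong face or through a boat (cis-fused or C9-epimeric bicycle); partial cleavage of the tert-butyl ester by the silyl triflate formed.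
   - Fallback (known chemistry, from 14, back at 19): both rings are closed in one operation by the established epoxide-initiated, allylsilane-terminated polyene cyclisation.
   - Geranyl bromide and PhSO2Na (DMF, 25 °C) give geranyl phenyl sulfone F1.
   - Shi epoxidation of the distal, more electron-rich alkene (fructose-derived ketone of the enantiomeric series that delivers the R epoxide, KHSO5, K2CO3, MeCN/H2O, 0 °C) gives the (R)-epoxy sulfone F2.
   - Its lithio derivative (n-BuLi, THF, −78 °C) is alkylated by 14 to the coupled sulfone F3.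
   - Na(Hg), Na2HPO4, MeOH, −20 °C removes the sulfonyl group to give the epoxy diene allylsilane F4.
   - MeAlCl2, CH2Cl2, −78 °C should close rings A and B through chair–chair folding to the 3-equatorial alcohol F5, the epoxide configuration controlling C5, C9 and C10.
   - Dess–Martin periodinane gives the 3-ketone F6; LiBH(s-Bu)3 (THF, −78 °C) should attack from the equatorial side to give the axial alcohol F7; Ac2O/DMAP then returns 19.

2. Step 13.
   - What may go wrong: poor facial selectivity if catalyst control opposes the bias of the neighbouring quaternary centre; slow reduction of the hindered ketone with competing hydroboration of the allylsilane alkene.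
   - Fallback (from 16, back at 17, no new compound): enzymatic reduction with an NADPH-dependent ketoreductase (alcohol dehydrogenase class) selected from a panel for R selectivity at the carbinol carbon, with glucose dehydrogenase/glucose for cofactor recycling in phosphate buffer pH 7 with i-PrOH/DMSO cosolvent at 30 °C. The enzyme pocket, not the substrate, then fixes the face, and no borane is present.

3. Step 11.
   - What may go wrong: proton exchange between product and enolate leading to double alkylation; O-alkylation at the alkoxide; self-condensation of the methyl ketone enolate.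
   - Fallback (from 5 with 14, back at 15): azaenolate alkylation. Ketone 5 and Me2NNH2 (EtOH, AcOH cat., 80 °C) give the dimethylhydrazone F8. LiN(i-Pr)2 (2.2 equiv, THF, −78 → 0 °C) and then 14 should give the mono-C-alkylated hydrazone F9. Cu(OAc)2 in THF/H2O at pH 7 and 25 °C hydrolyses it to 15.

**Further compounds**

F1 | step 14 | {[(2E)-3,7-dimethylocta-2,6-dien-1-yl]sulfonyl}benzene (geranyl phenyl sulfone) | CC(C)=CCC/C(C)=C/CS(=O)(=O)c1ccccc1
F2 | step 14 | {[(2E)-5-[(2R)-3,3-dimethyloxiran-2-yl]-3-methylpent-2-en-1-yl]sulfonyl}benzene | CC1(C)O[C@@H]1CC/C(C)=C/CS(=O)(=O)c1ccccc1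
F3 | step 14 | tert-butyl (3R,6Z,10E)-9-(benzenesulfonyl)-13-[(2R)-3,3-dimethyloxiran-2-yl]-3,11-dimethyl-7-[(trimethylsilyl)methyl]trideca-6,10-dienoate (C9 epimers) | CC1(C)O[C@@H]1CC/C(C)=C/C(C/C(C[Si](C)(C)C)=C/CC[C@@H](C)CC(=O)OC(C)(C)C)S(=O)(=O)c1ccccc1
F4 | step 14 | tert-butyl (3R,6Z,10E)-13-[(2R)-3,3-dimethyloxiran-2-yl]-3,11-dimethyl-7-[(trimethylsilyl)methyl]trideca-6,10-dienoate | CC1(C)O[C@@H]1CC/C(C)=C/CC/C(C[Si](C)(C)C)=C/CC[C@@H](C)CC(=O)OC(C)(C)C
F5 | step 14 | tert-butyl (3R)-5-[(1R,4aS,6R,8aS)-6-hydroxy-5,5,8a-trimethyl-2-methylidenedecahydronaphthalen-1-yl]-3-methylpentanoate | C=C1CC[C@@H]2C(C)(C)[C@H](O)CC[C@@]2(C)[C@@H]1CC[C@@H](C)CC(=O)OC(C)(C)C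
F6 | step 14 | tert-butyl (3R)-3-methyl-5-[(1R,4aS,8aS)-5,5,8a-trimethyl-2-methylidene-6-oxodecahydronaphthalen-1-yl]pentanoate | C=C1CC[C@@H]2C(C)(C)C(=O)CC[C@@]2(C)[C@@H]1CC[C@@H](C)CC(=O)OC(C)(C)C
F7 | step 14 | tert-butyl (3R)-5-[(1R,4aS,6S,8aS)-6-hydroxy-5,5,8a-trimethyl-2-methylidenedecahydronaphthalen-1-yl]-3-methylpentanoate | C=C1CC[C@@H]2C(C)(C)[C@@H](O)CC[C@@]2(C)[C@@H]1CC[C@@H](C)CC(=O)OC(C)(C)C
F0 | step 13 | none | none
F8 | step 11 | (1S,3R)-3-[1-(2,2-dimethylhydrazinylidene)ethyl]-2,2,3-trimethylcyclopentan-1-ol | C[C@]1(CC[C@@H](C1(C)C)O)C(C)=NN(C)C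
F9 | step 11 | tert-butyl (3R,6Z)-10-(2,2-dimethylhydrazinylidene)-10-[(1R,3S)-3-hydroxy-1,2,2-trimethylcyclopentyl]-3-methyl-7-[(trimethylsilyl)methyl]dec-6-enoate | C[C@]1(CC[C@@H](C1(C)C)O)C(CC/C(C[Si](C)(C)C)=C/CC[C@@H](C)CC(=O)OC(C)(C)C)=NN(C)C
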